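**Plan**

- Cuts (chromene numbering): first O1–C2 of the pyran ring, giving the open diprenylcatechol 13; then the two aryl–CH2 bonds of the prenyl groups on ring B; then the ring B aryl–CH2 bond of the propane chain.
- Forward order: ring A allylarene 4 and the symmetric dibromocatechol bis-MOM ether 6 are joined first (hydroboration, B-alkyl Suzuki–Miyaura). The prenyl groups follow one at a time (ortho-lithiation beside Br, then Br–Li exchange). The three MOM groups are removed and the pyran ring is closed last.
- Enabling feature: O1 and the C8–OH are the two oxygens of a ring B catechol, and C4 sits on C4a, ortho to O1. The pyran is therefore the redox isomer of a 3-prenyl ortho-quinone. Oxidation, tautomerisation to the vinylogous ortho-quinone methide and oxa-6π electrocyclisation make O1–C2 and at the same time tell apart the two catechol oxygens and the two prenyl groups without protecting groups.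
- Stereochemistry: the target has no stereocentre; the cis C3=C4 alkene is fixed by the ring.

Key step: step 8

Remark: phenols 1 and 5 are taken as catalogue compounds.

**Route**

Step 1
Reactants: 1 4-bromo-3-methoxyphenol
Product: 2 1-bromo-2-methoxy-4-(methoxymethoxy)benzene
Conditions: MOMCl, iPr2NEt, CH2Cl2, 0 → 23 °C
Reagents that add atoms: chloromethyl methyl ether (MOMCl), COCCl
Why: Williamson-type O-alkylation with the reactive α-chloro ether masks the ring A phenol as an acetal that should tolerate the organolithium, borane and basic palladium conditions ahead.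

Step 2
Reactants: 2 1-bromo-2-methoxy-4-(methoxymethoxy)benzene
Product: 4 2-methoxy-4-(methoxymethoxy)-1-(prop-2-en-1-yl)benzene, via aryllithium 3 (not isolated)
Conditions: n-BuLi, THF, −78 °C; then CuBr·SMe2 (10 mol %), allyl bromide, −78 → 0 °C
Reagents that add atoms: allyl bromide, C=CCBr
Why: Bromine–lithium exchange followed by copper-catalysed allylic substitution should place the three-carbon chain precursor ortho to OMe and para to the protected phenol.

Step 3
Reactants: 5 4,5-dibromobenzene-1,2-diol
Product: 6 1,2-dibromo-4,5-bis(methoxymethoxy)benzene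
Conditions: MOMCl (2.5 equiv), iPr2NEt, CH2Cl2, 0 → 23 °C
Reagents that add atoms: chloromethyl methyl ether (MOMCl), COCCl
Why: Double Williamson etherification gives a symmetric bis-acetal whose OMOM groups later assist ortho-lithiation and come off together with the ring A acetal.

Step 4
Reactants: 4 2-methoxy-4-(methoxymethoxy)-1-(prop-2-en-1-yl)benzene; 6 1,2-dibromo-4,5-bis(methoxymethoxy)benzene
Product: 8 1-bromo-2-{3-[2-methoxy-4-(methoxymethoxy)phenyl]propyl}-4,5-bis(methoxymethoxy)benzene, via B-alkyl-9-BBN 7 (not isolated)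
Conditions: 4, 9-BBN-H, THF, 0 → 23 °C; then 6 (2 equiv), PdCl2(dppf) (5 mol %), K3PO4 (3 M aq), THF/DMF, 60 °C
Reagents that add atoms: none
Why: Anti-Markovnikov hydroboration and B-alkyl Suzuki–Miyaura coupling should join the fragments; the two bromines of 6 are equivalent so no site selectivity is needed, and the new ortho-alkyl group slows a second coupling (excess 6 is recovered).

Step 5
Reactants: 8 1-bromo-2-{3-[2-methoxy-4-(methoxymethoxy)phenyl]propyl}-4,5-bis(methoxymethoxy)benzene
Product: 10 2-bromo-1-{3-[2-methoxy-4-(methoxymethoxy)phenyl]propyl}-4,5-bis(methoxymethoxy)-3-(3-methylbut-2-en-1-yl)benzene, via aryllithium 9 (not isolated)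
Conditions: LiN(iPr)2, THF, −78 °C; then CuBr·SMe2 (10 mol %), prenyl bromide, −78 → −30 °C
Reagents that add atoms: prenyl bromide (1-bromo-3-methylbut-2-ene), CC(C)=CCBr
Why: Directed ortho-lithiation should remove only the ring B hydrogen flanked by Br and OMOM (the ether-only positions need alkyllithiums), and copper-catalysed allylic substitution at the unhindered CH2 of prenyl bromide should give the linear prenyl group.

Step 6
Reactants: 10 2-bromo-1-{3-[2-methoxy-4-(methoxymethoxy)phenyl]propyl}-4,5-bis(methoxymethoxy)-3-(3-methylbut-2-en-1-yl)benzene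
Product: 12 1-{3-[2-methoxy-4-(methoxymethoxy)phenyl]propyl}-4,5-bis(methoxymethoxy)-2,3-bis(3-methylbut-2-en-1-yl)benzene, via aryllithium 11 (not isolated)
Conditions: t-BuLi (2.05 equiv), THF, −78 °C; then CuBr·SMe2 (10 mol %), prenyl bromide, −78 → 0 °C
Reagents that add atoms: prenyl bromide (1-bromo-3-methylbut-2-ene), CC(C)=CCBr
Why: Bromine–lithium exchange is faster than any deprotonation at −78 °C, and copper-catalysed SN2 prenylation of the aryllithium should put the second prenyl group exactly where the bromine stood.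

Step 7
Reactants: 12 1-{3-[2-methoxy-4-(methoxymethoxy)phenyl]propyl}-4,5-bis(methoxymethoxy)-2,3-bis(3-methylbut-2-en-1-yl)benzene
Product: 13 5-[3-(4-hydroxy-2-methoxyphenyl)propyl]-3,4-bis(3-methylbut-2-en-1-yl)benzene-1,2-diol
Conditions: HCl (1.25 M in MeOH), 0 → 23 °C, Ar; used at once
Reagents that add atoms: none
Why: Acid-catalysed transacetalisation with methanol should cleave the three aryl MOM ethers, with low temperature and short contact chosen so that the phenol next to a prenyl group does not add to the alkene.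

Step 8
Reactants: 13 5-[3-(4-hydroxy-2-methoxyphenyl)propyl]-3,4-bis(3-methylbut-2-en-1-yl)benzene-1,2-diol
Product: 16 kazinol N, via ortho-quinone 14 (not isolated), via ortho-quinone methide 15 (not isolated)
Conditions: Ag2O (1.05 equiv), Na2SO4, Et2O, 0 °C, filtration through Celite; then Et3N (0.2 equiv), PhMe, 23 → 50 °C, Ar
Reagents that add atoms: none
Why: Ag2O should take two hydrogens from the ring B catechol (the ring A monophenol is not oxidised) to give ortho-quinone 14, amine-mediated proton transfer from the prenyl CH2 beside a quinone carbonyl to the far carbonyl oxygen gives the vinylogous ortho-quinone methide 15, and 15 closes by thermal oxa-6π electrocyclisation in which the carbonyl oxygen (O1) bonds to the CMe2 terminus (C2) and ring B rearomatises. The closest known reaction types are the amine-mediated isomerisation of prenylquinones to 2,2-dimethylchromenols and the oxidative cyclisation of ortho-prenylphenols to 2,2-dimethylchromenes. The pyran closes in a six-atom disrotatory electrocyclic mode over O=C–C=C–C=C, not by ionic addition to the alkene, so no five-membered alternative exists. No stereocentre is formed and the cis C3=C4 alkene is imposed by the ring. The step needs selection between two prenyl groups and two catechol oxygens, and constitution decides both: only the prenyl on the carbon next to a quinone C=O can give an s-cis ortho-quinone methide, whereas the para-quinone methide tautomers (from the other prenyl and from the chain CH2) cannot cyclise and should revert to 14 while 15 is drained by aromatisation. Over-oxidation of the product phenol is limited by using one equivalent of Ag2O and removing the silver before the isomerisation.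

**Compound list**

1 | 4-bromo-3-methoxyphenol | COc1cc(O)ccc1Br | starting material
2 | 1-bromo-2-methoxy-4-(methoxymethoxy)benzene | COCOc1ccc(Br)c(OC)c1 | intermediate
3 | [2-methoxy-4-(methoxymethoxy)phenyl]lithium | [Li]c1ccc(OCOC)cc1OC | intermediate
4 | 2-methoxy-4-(methoxymethoxy)-1-(prop-2-en-1-yl)benzene | C=CCc1ccc(OCOC)cc1OC | intermediate
5 | 4,5-dibromobenzene-1,2-diol | Oc1cc(Br)c(Br)cc1O | starting material
6 | 1,2-dibromo-4,5-bis(methoxymethoxy)benzene | COCOc1cc(Br)c(Br)cc1OCOC | intermediate
7 | 9-{3-[2-methoxy-4-(methoxymethoxy)phenyl]propyl}-9-borabicyclo[3.3.1]nonane | COCOc1ccc(CCCB2C3CCCC2CCC3)c(OC)c1 | intermediate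
8 | 1-bromo-2-{3-[2-methoxy-4-(methoxymethoxy)phenyl]propyl}-4,5-bis(methoxymethoxy)benzene | COCOc1ccc(CCCc2cc(OCOC)c(OCOC)cc2Br)c(OC)c1 | intermediate
9 | (2-bromo-3-{3-[2-methoxy-4-(methoxymethoxy)phenyl]propyl}-5,6-bis(methoxymethoxy)phenyl)lithium | COCOc1ccc(CCCc2cc(OCOC)c(OCOC)c([Li])c2Br)c(OC)c1 | intermediate
10 | 2-bromo-1-{3-[2-methoxy-4-(methoxymethoxy)phenyl]propyl}-4,5-bis(methoxymethoxy)-3-(3-methylbut-2-en-1-yl)benzene | COCOc1ccc(CCCc2cc(OCOC)c(OCOC)c(CC=C(C)C)c2Br)c(OC)c1 | intermediate
11 | (2-{3-[2-methoxy-4-(methoxymethoxy)phenyl]propyl}-4,5-bis(methoxymethoxy)-6-(3-methylbut-2-en-1-yl)phenyl)lithium | COCOc1ccc(CCCc2cc(OCOC)c(OCOC)c(CC=C(C)C)c2[Li])c(OC)c1 | intermediate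
12 | 1-{3-[2-methoxy-4-(methoxymethoxy)phenyl]propyl}-4,5-bis(methoxymethoxy)-2,3-bis(3-methylbut-2-en-1-yl)benzene | COCOc1ccc(CCCc2cc(OCOC)c(OCOC)c(CC=C(C)C)c2CC=C(C)C)c(OC)c1 | intermediate
13 | 5-[3-(4-hydroxy-2-methoxyphenyl)propyl]-3,4-bis(3-methylbut-2-en-1-yl)benzene-1,2-diol | COc1cc(O)ccc1CCCc1cc(O)c(O)c(CC=C(C)C)c1CC=C(C)C | intermediate
14 | 5-[3-(4-hydroxy-2-methoxyphenyl)propyl]-3,4-bis(3-methylbut-2-en-1-yl)cyclohexa-3,5-diene-1,2-dione | COc1cc(O)ccc1CCCC1=CC(=O)C(=O)C(CC=C(C)C)=C1CC=C(C)C | intermediate
15 | (6Z)-2-hydroxy-4-[3-(4-hydroxy-2-methoxyphenyl)propyl]-5-(3-methylbut-2-en-1-yl)-6-(3-methylbut-2-en-1-ylidene)cyclohexa-2,4-dien-1-one | COc1cc(O)ccc1CCCC1=C(CC=C(C)C)/C(=C/C=C(C)C)C(=O)C(O)=C1 | intermediate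
16 | kazinol N, 6-[3-(4-hydroxy-2-methoxyphenyl)propyl]-2,2-dimethyl-5-(3-methylbut-2-en-1-yl)-2H-chromen-8-ol | COc1cc(O)ccc1CCCc1cc(O)c2c(c1CC=C(C)C)C=CC(C)(C)O2 | target

**Step count and risks**

Total step count: 8. Longest linear sequence: 7 steps (1 → 16 through steps 1, 2, 4, 5, 6, 7 and 8); the branch from 5 through steps 3 to 8 has 6 steps.

Steps most likely to fail:

1. Step 8. Ortho-quinone 14 may tautomerise towards the para-quinone methides of the second prenyl group or of the chain CH2 and leak from there to styrene-type catechols or oligomers instead of returning, and the product phenol may be oxidised further. The fallback closes the pyran before any competing benzylic C–H exists, by the aryl propargyl ether rearrangement. It sets out from 5 and comes back to the route at 16. Mono-O-alkylation of 5 with 3-chloro-3-methylbut-1-yne (DBU, CuCl2 cat., MeCN, 0 °C) should give 4,5-dibromo-2-[(2-methylbut-3-yn-2-yl)oxy]phenol F1. Heating F1 (N,N-diethylaniline, 150 °C) should give 5,6-dibromo-2,2-dimethyl-2H-chromen-8-ol F2 by Claisen rearrangement, enolisation, 1,5-hydrogen shift and oxa-6π closure. MOMCl and iPr2NEt should then give 5,6-dibromo-8-(methoxymethoxy)-2,2-dimethyl-2H-chromene F3. B-alkyl Suzuki–Miyaura coupling of F3 with borane 7 (PdCl2(dppf), K3PO4) at the less hindered C6–Br should give 5-bromo-6-{3-[2-methoxy-4-(methoxymethoxy)phenyl]propyl}-8-(methoxymethoxy)-2,2-dimethyl-2H-chromene F4. Bromine–lithium exchange with t-BuLi (THF, −78 °C) should convert F4 into (6-{3-[2-methoxy-4-(methoxymethoxy)phenyl]propyl}-8-(methoxymethoxy)-2,2-dimethyl-2H-chromen-5-yl)lithium F5, and CuBr·SMe2 with prenyl bromide should then give 6-{3-[2-methoxy-4-(methoxymethoxy)phenyl]propyl}-8-(methoxymethoxy)-2,2-dimethyl-5-(3-methylbut-2-en-1-yl)-2H-chromene F6. Methanolic HCl on F6 then gives 16; here no free phenol ever stands next to a prenyl group under acid.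

2. Step 5. The ortho-bromoaryllithium 9 may lose LiBr to an aryne, or metalation may be incomplete or stray onto the assembled diarylpropane. The fallback reverses the order of bond construction. It sets out from 6 and comes back at 10. The symmetric dibromide 6 is metalated at one of its two equivalent flanked C–H sites with TMPMgCl·LiCl (THF, 0 → 23 °C) to give [2,3-dibromo-5,6-bis(methoxymethoxy)phenyl]magnesium chloride F7, an arylmagnesium species that should not eliminate. Prenylation of F7 (CuBr·SMe2 cat., prenyl bromide) should give 1,2-dibromo-4,5-bis(methoxymethoxy)-3-(3-methylbut-2-en-1-yl)benzene F8. Site-selective B-alkyl Suzuki–Miyaura coupling of F8 with borane 7 at the bromine remote from the prenyl group (the less hindered C–Br) then gives 10.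

3. Step 7. Under protic acid the freed phenol may add to the neighbouring prenyl alkene (2,2-dimethylchroman formation) and the prenyl groups may be hydrated. The fallback replaces solvolysis by non-protic silyl transfer. It sets out from 12 and comes back at 13. TMSOTf and 2,2′-bipyridyl (CH2Cl2, 0 °C) should convert the three aryl MOM ethers of 12 into {5-[3-(2-methoxy-4-(trimethylsilyloxy)phenyl)propyl]-3,4-bis(3-methylbut-2-en-1-yl)-1,2-phenylene}bis(oxy)bis(trimethylsilane) F9, the methoxymethyl cation being taken up by the bipyridyl. Hydrolysis of F9 at neutral pH (H2O, THF, 23 °C) gives 13.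

**Further compounds**

F1 | step 8 | 4,5-dibromo-2-[(2-methylbut-3-yn-2-yl)oxy]phenol | C#CC(C)(C)Oc1cc(Br)c(Br)cc1O
F2 | step 8 | 5,6-dibromo-2,2-dimethyl-2H-chromen-8-ol | CC1(C)C=Cc2c(Br)c(Br)cc(O)c2O1
F3 | step 8 | 5,6-dibromo-8-(methoxymethoxy)-2,2-dimethyl-2H-chromene | COCOc1cc(Br)c(Br)c2C=CC(C)(C)Oc12
F4 | step 8 | 5-bromo-6-{3-[2-methoxy-4-(methoxymethoxy)phenyl]propyl}-8-(methoxymethoxy)-2,2-dimethyl-2H-chromene | COCOc1ccc(CCCc2cc(OCOC)c3OC(C)(C)C=Cc3c2Br)c(OC)c1
F5 | step 8 | (6-{3-[2-methoxy-4-(methoxymethoxy)phenyl]propyl}-8-(methoxymethoxy)-2,2-dimethyl-2H-chromen-5-yl)lithium | COCOc1ccc(CCCc2cc(OCOC)c3OC(C)(C)C=Cc3c2[Li])c(OC)c1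
F6 | step 8 | 6-{3-[2-methoxy-4-(methoxymethoxy)phenyl]propyl}-8-(methoxymethoxy)-2,2-dimethyl-5-(3-methylbut-2-en-1-yl)-2H-chromene | COCOc1ccc(CCCc2cc(OCOC)c3OC(C)(C)C=Cc3c2CC=C(C)C)c(OC)c1
F7 | step 5 | [2,3-dibromo-5,6-bis(methoxymethoxy)phenyl]magnesium chloride | COCOc1cc(Br)c(Br)c([Mg]Cl)c1OCOC
F8 | step 5 | 1,2-dibromo-4,5-bis(methoxymethoxy)-3-(3-methylbut-2-en-1-yl)benzene | COCOc1cc(Br)c(Br)c(CC=C(C)C)c1OCOC
F9 | step 7 | {5-[3-(2-methoxy-4-(trimethylsilyloxy)phenyl)propyl]-3,4-bis(3-methylbut-2-en-1-yl)-1,2-phenylene}bis(oxy)bis(trimethylsilane) | COc1cc(O[Si](C)(C)C)ccc1CCCc1cc(O[Si](C)(C)C)c(O[Si](C)(C)C)c(CC=C(C)C)c1CC=C(C)C
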